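**Direct plan and its weak points**

A direct plan would build ring C stepwise from two protected halves. An arylmagnesium reagent from aryl iodide A1 (ring A, mixed PMB/TBS protection) would open the terminal epoxide A3, which would come from a Sharpless kinetic resolution of the racemic aryl vinyl carbinol A2. Desilylation to triol A4, intramolecular Mitsunobu etherification to protected epicatechin A5, acylation and hydrogenolysis would finish.
- The kinetic resolution that sets both stereocentres would be weak because at best half of A2 can end up in A3 and the rest is discarded.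
- The run-up to A1 would be weak because protection, C–H oxidation, iodination and silylation are spent on a simple phloroglucinol nucleophile without forming one bond of the skeleton.
- The ring closure by SN2 displacement at the 3,4-dialkoxybenzylic carbinol of A4 would be weak because this centre ionises easily, so the 2,3-cis relationship can leak to the trans isomer or to elimination, and the ester still needs a separate late step.

**Retrosynthetic overview of the new route**

- Ring C is cut across O1–C2 and C3–C4 at once. The C4 methylene flanked by the phloroglucinol ring A (C4a, C8a–O1) is read as an ortho-quinone methide, and the cis C2(aryl)–C3(O-acyl) pair as the (Z)-enol ester of the same 4-hydroxybenzoic acid that the target carries.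
- Rings A and B and the benzoate ring come ready-made from three commercial aromatics. Ring C is the only ring formed, in one catalytic asymmetric oxa-[4+2] cycloaddition that sets C2 and C3 together and brings the ester in.
- The enol ester comes from an aryl alkyne and the acid by ruthenium-catalysed anti-Markovnikov addition. The quinone methide precursor is a salicyl alcohol, two steps from 2,4,6-trihydroxybenzaldehyde.
- The design needs no resolution, no substitution at the benzylic carbinol, no separate acylation, and only benzyl protection, removed in one hydrogenolysis.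

Key step: step 5

Remark: the sense of induction of the chiral acid in step 5 cannot be derived safely from precedent. The two enantiomers of the catalyst are equally available; a first run would show which one makes the (2R,3R) product prevail.

**Route**

Step 1
Reactants: 1 2,4,6-trihydroxybenzaldehyde
Product: 2 2,4-bis(benzyloxy)-6-hydroxybenzaldehyde
Conditions: BnBr (2.05 eq), K2CO3 (2.1 eq), DMF, 0 °C→rt
Reagents that add atoms: benzyl bromide, BrCc1ccccc1
Why: Williamson ether synthesis under stoichiometric control, in which the 4-OH and one ortho OH are alkylated while the remaining ortho OH, held in a hydrogen bond to the formyl oxygen, stays free.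

Step 2
Reactants: 2 2,4-bis(benzyloxy)-6-hydroxybenzaldehyde
Product: 3 3,5-bis(benzyloxy)-2-(hydroxymethyl)phenol
Conditions: NaBH4 (1.0 eq), THF/MeOH, −10→0 °C; sat. aq. NH4Cl; used at once without chromatography on acidic silica
Reagents that add atoms: none
Why: Borohydride 1,2-reduction of the aldehyde, with low temperature and neutral work-up to keep the electron-rich salicyl alcohol from ionising early.

Step 3
Reactants: 4 3,4-bis(benzyloxy)benzaldehyde
Product: 5 1,2-bis(benzyloxy)-4-ethynylbenzene
Conditions: dimethyl (1-diazo-2-oxopropyl)phosphonate (1.3 eq), K2CO3 (2 eq), MeOH/THF, 0 °C→rt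
Reagents that add atoms: dimethyl (1-diazo-2-oxopropyl)phosphonate, CC(=O)C(=[N+]=[N-])P(=O)(OC)OC
Why: Seyferth–Gilbert homologation in the Ohira–Bestmann variant, in which the diazomethylphosphonate anion formed by methanolysis adds to the aldehyde and loss of N2 with a 1,2-hydride shift gives the terminal alkyne.

Step 4
Reactants: 5 1,2-bis(benzyloxy)-4-ethynylbenzene; 6 4-(benzyloxy)benzoic acid
Product: 7 (Z)-2-[3,4-bis(benzyloxy)phenyl]ethenyl 4-(benzyloxy)benzoate
Conditions: 6 (1.05 eq), Ru(η3-CH2CMeCH2)2(Ph2P(CH2)4PPh2) (2 mol%), toluene, 60 °C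
Reagents that add atoms: none
Why: Ruthenium-vinylidene anti-Markovnikov hydro-oxycarbonylation of a terminal alkyne, in which the carboxylate adds to the α-carbon of the vinylidene and protonolysis leaves aryl and acyloxy groups cis, so the (Z)-alk-1-enyl ester should form.

Step 5
Reactants: 3 3,5-bis(benzyloxy)-2-(hydroxymethyl)phenol; 7 (Z)-2-[3,4-bis(benzyloxy)phenyl]ethenyl 4-(benzyloxy)benzoate
Product: 9 (2R,3R)-5,7-bis(benzyloxy)-2-[3,4-bis(benzyloxy)phenyl]-3,4-dihydro-2H-chromen-3-yl 4-(benzyloxy)benzoate, via ortho-quinone methide 8 (not isolated)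
Conditions: 7 (1.0 eq), [H8]-BINOL N-triflylphosphoramide with 3,3′-bis(2,4,6-triisopropylphenyl) groups (10 mol%, enantiomer chosen for the configuration of 9), 5 Å MS, CHCl3, −30 °C; 3 (1.6 eq) added by syringe pump over 8 h
Reagents that add atoms: none
Why: Proposed new method: the chiral acid ionises 3 with loss of water to the ortho-quinone methide 8, which stays hydrogen-bonded or ion-paired to the catalyst anion and is trapped by the styrene-type C=C of 7 in an inverse-electron-demand oxa-[4+2] cycloaddition (hetero-Diels–Alder); the closest known reaction type is the chiral N-triflylphosphoramide- or phosphoric acid-catalysed cycloaddition of ortho-quinone methides, formed in situ from ortho-hydroxybenzyl alcohols, with styrenes, vinyl sulfides and enecarbamates, and new here are the enol ester as 2π partner and a quinone methide with an unsubstituted methylene, so that both stereocentres arise on the dienophile. Ring C closes in this single [4+2] event by forming C3–C4 and O1–C2, with C–C bond formation running ahead of C–O bond formation. The regiochemistry follows from the polarisation of 7: the 3,4-dialkoxyphenyl group is a far stronger donor than the cross-conjugated acyloxy oxygen, so the acyloxy-bearing carbon attacks the electrophilic methylene (C4) and the developing benzylic cation is captured by O1. The relative configuration is controlled by the alkene geometry, since suprafacial addition to the (Z)-enol ester places the C2 aryl and C3 acyloxy groups cis. The absolute configuration is controlled by the catalyst, whose 3,3′-aryl groups shield one face of the bound quinone methide while the cis-disubstituted dienophile adds endo to the open face. The step needs cycloaddition to outrun Friedel–Crafts self-alkylation of the electron-rich rings and ring closure to outrun rotation in any benzylic cation; slow addition of 3 (low concentration of 3 and 8), a weakly polar solvent and low temperature are meant to secure both.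

Step 6
Reactants: 9 (2R,3R)-5,7-bis(benzyloxy)-2-[3,4-bis(benzyloxy)phenyl]-3,4-dihydro-2H-chromen-3-yl 4-(benzyloxy)benzoate
Product: 10 epicatechin 3-O-p-hydroxybenzoate, (2R,3R)-2-(3,4-dihydroxyphenyl)-5,7-dihydroxy-3,4-dihydro-2H-chromen-3-yl 4-hydroxybenzoate
Conditions: H2 (1 atm), 20% Pd(OH)2/C, THF/MeOH, rt
Reagents that add atoms: none
Why: Catalytic hydrogenolysis of the five aryl benzyl ethers, under which the secondary benzoate, the C2–O1 bond and both stereocentres should persist at 1 atm and room temperature.

**Compound list**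

1 | 2,4,6-trihydroxybenzaldehyde | O=Cc1c(O)cc(O)cc1O | starting material
2 | 2,4-bis(benzyloxy)-6-hydroxybenzaldehyde | O=Cc1c(O)cc(OCc2ccccc2)cc1OCc1ccccc1 | intermediate
3 | 3,5-bis(benzyloxy)-2-(hydroxymethyl)phenol | OCc1c(O)cc(OCc2ccccc2)cc1OCc1ccccc1 | intermediate
4 | 3,4-bis(benzyloxy)benzaldehyde | O=Cc1ccc(OCc2ccccc2)c(OCc2ccccc2)c1 | starting material
5 | 1,2-bis(benzyloxy)-4-ethynylbenzene | C#Cc1ccc(OCc2ccccc2)c(OCc2ccccc2)c1 | intermediate
6 | 4-(benzyloxy)benzoic acid | OC(=O)c1ccc(OCc2ccccc2)cc1 | starting material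
7 | (Z)-2-[3,4-bis(benzyloxy)phenyl]ethenyl 4-(benzyloxy)benzoate | O=C(O/C=C\c1ccc(OCc2ccccc2)c(OCc2ccccc2)c1)c1ccc(OCc2ccccc2)cc1 | intermediate
8 | 3,5-bis(benzyloxy)-6-methylidenecyclohexa-2,4-dien-1-one (ortho-quinone methide) | C=C1C(=O)C=C(OCc2ccccc2)C=C1OCc1ccccc1 | intermediate (not isolated)
9 | (2R,3R)-5,7-bis(benzyloxy)-2-[3,4-bis(benzyloxy)phenyl]-3,4-dihydro-2H-chromen-3-yl 4-(benzyloxy)benzoate | O=C(O[C@@H]1Cc2c(OCc3ccccc3)cc(OCc3ccccc3)cc2O[C@@H]1c1ccc(OCc2ccccc2)c(OCc2ccccc2)c1)c1ccc(OCc2ccccc2)cc1 | intermediate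
10 | epicatechin 3-O-p-hydroxybenzoate, (2R,3R)-2-(3,4-dihydroxyphenyl)-5,7-dihydroxy-3,4-dihydro-2H-chromen-3-yl 4-hydroxybenzoate | O=C(O[C@@H]1Cc2c(O)cc(O)cc2O[C@@H]1c1ccc(O)c(O)c1)c1ccc(O)cc1 | target

**Step count and risks**

Total steps: 6. Longest linear sequence: 4 steps (1 → 2 → 3 → 9 → 10, or 4 → 5 → 7 → 9 → 10).

Steps most likely to fail:

1. Step 5 (Proposed new method).
 - What may go wrong: Friedel–Crafts self-alkylation of the electron-rich rings of 3 or 9 by the quinone methide may outrun the cycloaddition. A stepwise cationic course may allow rotation about C2–C3 before ring closure and leak to the 2,3-trans isomer. Facial discrimination by the catalyst may be poor.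
 - Fallback (known chemistry): it sets out from 2 and 4 and comes back to the route at 9. Ring C is again closed through O1–C2 and C3–C4, and the stereocentres are set by dynamic kinetic resolution.
 - Henry condensation of 4 with nitromethane (NH4OAc, AcOH, 100 °C) would give (E)-1,2-bis(benzyloxy)-4-(2-nitroethenyl)benzene F1.
 - The domino oxa-Michael/Henry/dehydration of 2 with F1 (DABCO, MeCN, 60 °C) would close ring C as racemic 5,7-bis(benzyloxy)-2-[3,4-bis(benzyloxy)phenyl]-3-nitro-2H-chromene F2.
 - Reductive hydrolysis of the nitroalkene (Fe powder, AcOH/EtOH/H2O, 70 °C) would give racemic 5,7-bis(benzyloxy)-2-[3,4-bis(benzyloxy)phenyl]-2H-chromen-3(4H)-one F3. Its C2–H, flanked by aryl, ring oxygen and carbonyl, should epimerise readily.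
 - Asymmetric transfer hydrogenation under dynamic kinetic resolution (RuCl(TsDPEN)(p-cymene), HCO2H/Et3N, CH2Cl2, rt; catalyst antipode fixed in a test run) should reduce one enantiomer of the equilibrating ketone from the face anti to the C2 aryl group. This should give the cis alcohol (2R,3R)-5,7-bis(benzyloxy)-2-[3,4-bis(benzyloxy)phenyl]-3,4-dihydro-2H-chromen-3-ol F4.
 - Steglich esterification of F4 with 6 (DCC, DMAP, CH2Cl2) returns to 9.

2. Step 2.
 - What may go wrong: the phenoxide may expel the benzylic oxygen as the borate, and the resulting quinone methide would be reduced further to the ortho-cresol. The product may also self-condense during concentration.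
 - Fallback: it sets out from 2 and comes back at 3, with the phenol masked so that the phenoxide-driven pathway is closed.
 - Silylation of 2 (TBSCl, imidazole, DMF) would give 2,4-bis(benzyloxy)-6-[(tert-butyldimethylsilyl)oxy]benzaldehyde F5.
 - Reduction of F5 with DIBAL-H (CH2Cl2, −78 °C) would give {2,4-bis(benzyloxy)-6-[(tert-butyldimethylsilyl)oxy]phenyl}methanol F6.
 - Buffered desilylation of F6 (TBAF/AcOH, THF, 0 °C) returns to 3.

3. Step 4.
 - What may go wrong: competing Markovnikov addition, partial formation of the (E)-isomer, or head-to-head dimerisation of the electron-rich alkyne at the ruthenium vinylidene.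
 - Fallback: it sets out from 5 and comes back at 7, with the alkene geometry fixed before the C–O bond is made.
 - Rhodium-catalysed trans-hydroboration of 5 ([Rh(cod)Cl]2, P(i-Pr)3, Et3N, pinacolborane, cyclohexane, rt) would give 2-{(Z)-2-[3,4-bis(benzyloxy)phenyl]ethenyl}-4,4,5,5-tetramethyl-1,3,2-dioxaborolane F7.
 - KHF2 (MeOH/H2O) would convert F7 into potassium {(Z)-2-[3,4-bis(benzyloxy)phenyl]ethenyl}trifluoroborate F8.
 - Copper-catalysed oxidative (Chan–Lam-type) coupling of F8 with 6 (CuBr, DMAP, 4 Å MS, O2, CH2Cl2, 40 °C) should give 7 with retention of the alkene geometry.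

**Further compounds**

F1 | step 5 | (E)-1,2-bis(benzyloxy)-4-(2-nitroethenyl)benzene | [O-][N+](=O)/C=C/c1ccc(OCc2ccccc2)c(OCc2ccccc2)c1
F2 | step 5 | rac-5,7-bis(benzyloxy)-2-[3,4-bis(benzyloxy)phenyl]-3-nitro-2H-chromene | [O-][N+](=O)C1=Cc2c(OCc3ccccc3)cc(OCc3ccccc3)cc2OC1c1ccc(OCc2ccccc2)c(OCc2ccccc2)c1
F3 | step 5 | rac-5,7-bis(benzyloxy)-2-[3,4-bis(benzyloxy)phenyl]-2H-chromen-3(4H)-one | O=C1Cc2c(OCc3ccccc3)cc(OCc3ccccc3)cc2OC1c1ccc(OCc2ccccc2)c(OCc2ccccc2)c1
F4 | step 5 | (2R,3R)-5,7-bis(benzyloxy)-2-[3,4-bis(benzyloxy)phenyl]-3,4-dihydro-2H-chromen-3-ol | O[C@@H]1Cc2c(OCc3ccccc3)cc(OCc3ccccc3)cc2O[C@@H]1c1ccc(OCc2ccccc2)c(OCc2ccccc2)c1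
F5 | step 2 | 2,4-bis(benzyloxy)-6-[(tert-butyldimethylsilyl)oxy]benzaldehyde | O=Cc1c(O[Si](C)(C)C(C)(C)C)cc(OCc2ccccc2)cc1OCc1ccccc1
F6 | step 2 | {2,4-bis(benzyloxy)-6-[(tert-butyldimethylsilyl)oxy]phenyl}methanol | OCc1c(O[Si](C)(C)C(C)(C)C)cc(OCc2ccccc2)cc1OCc1ccccc1
F7 | step 4 | 2-{(Z)-2-[3,4-bis(benzyloxy)phenyl]ethenyl}-4,4,5,5-tetramethyl-1,3,2-dioxaborolane | CC1(C)OB(/C=C\c2ccc(OCc3ccccc3)c(OCc3ccccc3)c2)OC1(C)C
F8 | step 4 | potassium {(Z)-2-[3,4-bis(benzyloxy)phenyl]ethenyl}trifluoroborate | [K+].F[B-](F)(F)/C=C\c1ccc(OCc2ccccc2)c(OCc2ccccc2)c1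
A1 | direct plan | tert-butyl{2-iodo-3,5-bis[(4-methoxybenzyl)oxy]phenoxy}dimethylsilane | COc1ccc(COc2cc(O[Si](C)(C)C(C)(C)C)c(I)c(OCc3ccc(OC)cc3)c2)cc1
A2 | direct plan | rac-1-[3,4-bis(benzyloxy)phenyl]prop-2-en-1-ol | C=CC(O)c1ccc(OCc2ccccc2)c(OCc2ccccc2)c1
A3 | direct plan | (S)-[3,4-bis(benzyloxy)phenyl][(2R)-oxiran-2-yl]methanol | O[C@H]([C@H]1CO1)c1ccc(OCc2ccccc2)c(OCc2ccccc2)c1
A4 | direct plan | (1S,2R)-1-[3,4-bis(benzyloxy)phenyl]-3-{2-hydroxy-4,6-bis[(4-methoxybenzyl)oxy]phenyl}propane-1,2-diol | O[C@H]([C@H](O)Cc1c(O)cc(OCc2ccc(OC)cc2)cc1OCc1ccc(OC)cc1)c1ccc(OCc2ccccc2)c(OCc2ccccc2)c1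
A5 | direct plan | (2R,3R)-2-[3,4-bis(benzyloxy)phenyl]-5,7-bis[(4-methoxybenzyl)oxy]-3,4-dihydro-2H-chromen-3-ol | O[C@@H]1Cc2c(OCc3ccc(OC)cc3)cc(OCc3ccc(OC)cc3)cc2O[C@@H]1c1ccc(OCc2ccccc2)c(OCc2ccccc2)c1
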